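## Retrosynthetic overview

1. The target comes from (2S)-5,7,8,2',6'-pentamethoxyflavanone by chelation-directed cleavage of the 5-O-methyl group (last step, no ring formed).
2. Ring C comes from an open-chain 2-(2,6-dimethoxybenzyloxy)aryl diazomethyl ketone. The key C2–C3 bond is made by enantioselective insertion of a rhodium α-keto carbenoid into the benzylic O–CH2 group. The carbenoid is an enolonium equivalent: the ketone α-carbon, the nucleophile of every aldol or chalcone route, is made electrophilic and joined to the electron-rich ether carbon, the other donor carbon of the precursor. C2 is set in the same event.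
3. The diazoketone comes from the aryl methyl ketone (diazo transfer), which comes from 2-hydroxy-3,4,6-trimethoxyacetophenone and 2,6-dimethoxybenzyl alcohol (achiral O1–C2 ether bond).
4. The acetophenone comes from 1,2,3,5-tetramethoxybenzene by Friedel–Crafts acetylation with in-flask ortho-demethylation.
5. Ring order: rings A and B are bought as intact benzenes; ring C is the only ring made and is closed in step 4.

Assumption: the sense of induction of the chiral dirhodium catalyst in step 4 cannot be predicted with certainty; the prolinate catalyst (from L- or D-proline) is used as whichever enantiomer gives the 2S series (checked by circular dichroism and chiral HPLC).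

## Route

Step 1
Reactants: 1 1,2,3,5-tetramethoxybenzene
Product: 3 1-(2-hydroxy-3,4,6-trimethoxyphenyl)ethan-1-one, via 2,3,4,6-tetramethoxyacetophenone 2 (not isolated)
Conditions: AcCl (1.1 equiv), AlCl3 (2.2 equiv), CH2Cl2, 0 °C to rt; ice/aq. HCl
Reagents that add atoms: acetyl chloride, CC(Cl)=O
Why: Friedel–Crafts acylation at the only type of free ring position, followed in the same flask by AlCl3-mediated cleavage of the most crowded ortho-methoxy group (flanked by the acetyl group and the 3-OMe and chelated to aluminium through the carbonyl), the usual selectivity for polymethoxyacetophenones; no stereocentre.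

Step 2
Reactants: 3 1-(2-hydroxy-3,4,6-trimethoxyphenyl)ethan-1-one; 4 (2,6-dimethoxyphenyl)methanol
Product: 5 1-{2-[(2,6-dimethoxyphenyl)methoxy]-3,4,6-trimethoxyphenyl}ethan-1-one
Conditions: PPh3, DIAD, THF, 0 °C to rt
Reagents that add atoms: none
Why: Mitsunobu etherification, in which the hydrogen-bonded but sufficiently acidic phenol displaces the activated primary benzylic oxyphosphonium under neutral conditions, so the unstable 2,6-dimethoxybenzyl halide need not be handled; no stereocentre.

Step 3
Reactants: 5 1-{2-[(2,6-dimethoxyphenyl)methoxy]-3,4,6-trimethoxyphenyl}ethan-1-one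
Product: 7 2-diazo-1-{2-[(2,6-dimethoxyphenyl)methoxy]-3,4,6-trimethoxyphenyl}ethan-1-one, via trifluoroacetyl diketone 6 (not isolated)
Conditions: LiN(SiMe3)2, THF, −78 °C; CF3CO2CH2CF3; aq. HCl quench, crude carried on; MsN3, Et3N, H2O, MeCN, rt
Reagents that add atoms: methanesulfonyl azide, CS(=O)(=O)N=[N+]=[N-] (the two diazo nitrogens); 2,2,2-trifluoroethyl trifluoroacetate, O=C(OCC(F)(F)F)C(F)(F)F (its CF3CO group is carried only in 6)
Why: Danheiser detrifluoroacetylative diazo transfer (Regitz type), in which Claisen trifluoroacetylation of the only enolisable position activates the methyl ketone so that the sulfonyl azide delivers N2 while the trifluoroacetyl group is cleaved; the ethers are inert to these basic conditions; no stereocentre.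

Step 4
Reactants: 7 2-diazo-1-{2-[(2,6-dimethoxyphenyl)methoxy]-3,4,6-trimethoxyphenyl}ethan-1-one
Product: 8 (2S)-2-(2,6-dimethoxyphenyl)-5,7,8-trimethoxy-2,3-dihydro-4H-chromen-4-one
Conditions: dirhodium tetrakis[N-(benzenesulfonyl)prolinate] (1 mol %, enantiomer giving the (2S) product), CH2Cl2, 0 °C to rt, slow addition of 7; recrystallisation (EtOAc–hexane) to raise ee
Reagents that add atoms: none
Why: Enantioselective intramolecular rhodium-carbenoid C–H insertion (1,6-insertion), in which loss of N2 gives an electrophilic α-keto carbenoid at C3 (an enolonium equivalent) that inserts into the hydridic benzylic C–H next to the ether oxygen through a six-membered transition state, the chiral prolinate ligands selecting one of the two enantiotopic benzylic hydrogens so that C2 is formed directly as S; this is the known behaviour of 2-alkoxyaryl diazoketones, which give 2-substituted chroman-4-ones with this catalyst family.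

Step 5
Reactants: 8 (2S)-2-(2,6-dimethoxyphenyl)-5,7,8-trimethoxy-2,3-dihydro-4H-chromen-4-one
Product: 9 (2S)-2-(2,6-dimethoxyphenyl)-5-hydroxy-7,8-dimethoxy-2,3-dihydro-4H-chromen-4-one
Conditions: BCl3 (1.2 equiv), CH2Cl2, −78 to −20 °C, 30 min; cold aq. NaHCO3
Reagents that add atoms: none
Why: Chelation-controlled Lewis-acid ether cleavage, in which BCl3 binds between the C4 carbonyl and the peri 5-OMe so that only this methyl is removed at low temperature, the 7-, 8-, 2'- and 6'-methoxy groups stay, and the short, cold, base-free protocol leaves the C2 stereocentre from step 4 untouched.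

## Compound list

1 | 1,2,3,5-tetramethoxybenzene | COc1cc(OC)c(OC)c(OC)c1 | starting material
2 | 1-(2,3,4,6-tetramethoxyphenyl)ethan-1-one | CC(=O)c1c(OC)cc(OC)c(OC)c1OC | intermediate
3 | 1-(2-hydroxy-3,4,6-trimethoxyphenyl)ethan-1-one | CC(=O)c1c(OC)cc(OC)c(OC)c1O | intermediate
4 | (2,6-dimethoxyphenyl)methanol | COc1cccc(OC)c1CO | starting material
5 | 1-{2-[(2,6-dimethoxyphenyl)methoxy]-3,4,6-trimethoxyphenyl}ethan-1-one | CC(=O)c1c(OC)cc(OC)c(OC)c1OCc1c(OC)cccc1OC | intermediate
6 | 1-{2-[(2,6-dimethoxyphenyl)methoxy]-3,4,6-trimethoxyphenyl}-4,4,4-trifluorobutane-1,3-dione | O=C(CC(=O)C(F)(F)F)c1c(OC)cc(OC)c(OC)c1OCc1c(OC)cccc1OC | intermediate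
7 | 2-diazo-1-{2-[(2,6-dimethoxyphenyl)methoxy]-3,4,6-trimethoxyphenyl}ethan-1-one | [N-]=[N+]=CC(=O)c1c(OC)cc(OC)c(OC)c1OCc1c(OC)cccc1OC | intermediate
8 | (2S)-2-(2,6-dimethoxyphenyl)-5,7,8-trimethoxy-2,3-dihydro-4H-chromen-4-one | COc1cc(OC)c2c(c1OC)O[C@H](c1c(OC)cccc1OC)CC2=O | intermediate
9 | (2S)-2-(2,6-dimethoxyphenyl)-5-hydroxy-7,8-dimethoxy-2,3-dihydro-4H-chromen-4-one | COc1cc(O)c2c(c1OC)O[C@H](c1c(OC)cccc1OC)CC2=O | target

## Step count and risks

Total step count: 5. Longest linear sequence: 5 (1 → 3 → 5 → 7 → 8 → 9).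

**Most likely to fail, first: step 4.** The acceptor-only carbenoid may divert in three ways:
- oxonium-ylide formation at the benzyl ether oxygen followed by a 1,2-benzyl shift to a 2-benzylbenzofuran-3-one;
- insertion into the C–H of the other ortho-methoxy group;
- only moderate ee.

Fallback, setting out from 5 and coming back at 8: C-acylation of the methyl ketone (NaH, dibenzyl carbonate, toluene, 80 °C) gives benzyl 3-{2-[(2,6-dimethoxyphenyl)methoxy]-3,4,6-trimethoxyphenyl}-3-oxopropanoate F1. Regitz diazo transfer (4-acetamidobenzenesulfonyl azide, Et3N, MeCN) gives the benzyl α-diazo-β-keto ester F2. This stabilised acceptor/acceptor carbenoid precursor is decomposed with dirhodium tetrakis[N-phthaloyl-tert-leucinate] (the enantiomer that delivers 2S; toluene, 0 °C), the catalyst class best documented for enantioselective insertions of α-diazo-β-keto esters. The product is benzyl (2S,3R)-2-(2,6-dimethoxyphenyl)-5,7,8-trimethoxy-4-oxochromane-3-carboxylate F3; the C3 configuration is irrelevant. Neutral hydrogenolysis (H2, Pd/C, EtOAc, rt) liberates (2S,3R)-2-(2,6-dimethoxyphenyl)-5,7,8-trimethoxy-4-oxochromane-3-carboxylic acid F4, which loses CO2 on warming to 50 °C and rejoins the route at 8.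

**Second: step 5.** The Lewis acid could ionise the C2–O1 bond (a benzylic position activated by the 2,6-dimethoxyphenyl group), causing ring opening and racemisation, or could attack the crowded 8-OMe.

Fallback, setting out from 3 and coming back at 9, with the 5-oxygen carried as a fluoride-labile silyl ether so that no Lewis acid ever meets the stereocentre: AlCl3 in MeCN at reflux removes the chelated 6-O-methyl of 3 to give 1-(2,6-dihydroxy-3,4-dimethoxyphenyl)ethan-1-one F5. The less hindered hydroxyl is silylated (iPr3SiCl, imidazole, DMF) to 1-{2-hydroxy-3,4-dimethoxy-6-[(triisopropylsilyl)oxy]phenyl}ethan-1-one F6. Mitsunobu coupling with 4 gives 1-{2-[(2,6-dimethoxyphenyl)methoxy]-3,4-dimethoxy-6-[(triisopropylsilyl)oxy]phenyl}ethan-1-one F7. The same trifluoroacetylation and diazo transfer proceed through the trifluoroacetyl diketone F8 to the silyl-protected diazoketone F9. The same rhodium prolinate insertion (catalyst of the appropriate hand) gives (2S)-2-(2,6-dimethoxyphenyl)-7,8-dimethoxy-5-[(triisopropylsilyl)oxy]chroman-4-one F10. Bu4NF buffered with AcOH (THF, 0 °C) then frees the phenol and arrives at 9.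

**Third: step 2.** The phenol is hindered and hydrogen-bonded, and the electron-rich benzyl oxyphosphonium may C-benzylate ring A instead.

Fallback, setting out from 4 and coming back at 5: shaking 4 with concentrated aqueous HCl in toluene gives 2-(chloromethyl)-1,3-dimethoxybenzene F11, used at once. Williamson alkylation of 3 (K2CO3, catalytic Bu4NI, DMF, rt to 50 °C) then delivers 5.

## Further compounds

F1 | step 4 | benzyl 3-{2-[(2,6-dimethoxyphenyl)methoxy]-3,4,6-trimethoxyphenyl}-3-oxopropanoate | O=C(CC(=O)OCc1ccccc1)c1c(OC)cc(OC)c(OC)c1OCc1c(OC)cccc1OC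
F2 | step 4 | benzyl 2-diazo-3-{2-[(2,6-dimethoxyphenyl)methoxy]-3,4,6-trimethoxyphenyl}-3-oxopropanoate | [N-]=[N+]=C(C(=O)OCc1ccccc1)C(=O)c1c(OC)cc(OC)c(OC)c1OCc1c(OC)cccc1OC
F3 | step 4 | benzyl (2S,3R)-2-(2,6-dimethoxyphenyl)-5,7,8-trimethoxy-4-oxochromane-3-carboxylate | COc1cc(OC)c2c(c1OC)O[C@H](c1c(OC)cccc1OC)[C@@H](C(=O)OCc1ccccc1)C2=O
F4 | step 4 | (2S,3R)-2-(2,6-dimethoxyphenyl)-5,7,8-trimethoxy-4-oxochromane-3-carboxylic acid | COc1cc(OC)c2c(c1OC)O[C@H](c1c(OC)cccc1OC)[C@@H](C(O)=O)C2=O
F5 | step 5 | 1-(2,6-dihydroxy-3,4-dimethoxyphenyl)ethan-1-one | CC(=O)c1c(O)cc(OC)c(OC)c1O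
F6 | step 5 | 1-{2-hydroxy-3,4-dimethoxy-6-[(triisopropylsilyl)oxy]phenyl}ethan-1-one | CC(=O)c1c(O[Si](C(C)C)(C(C)C)C(C)C)cc(OC)c(OC)c1O
F7 | step 5 | 1-{2-[(2,6-dimethoxyphenyl)methoxy]-3,4-dimethoxy-6-[(triisopropylsilyl)oxy]phenyl}ethan-1-one | CC(=O)c1c(O[Si](C(C)C)(C(C)C)C(C)C)cc(OC)c(OC)c1OCc1c(OC)cccc1OC
F8 | step 5 | 1-{2-[(2,6-dimethoxyphenyl)methoxy]-3,4-dimethoxy-6-[(triisopropylsilyl)oxy]phenyl}-4,4,4-trifluorobutane-1,3-dione | O=C(CC(=O)C(F)(F)F)c1c(O[Si](C(C)C)(C(C)C)C(C)C)cc(OC)c(OC)c1OCc1c(OC)cccc1OC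
F9 | step 5 | 2-diazo-1-{2-[(2,6-dimethoxyphenyl)methoxy]-3,4-dimethoxy-6-[(triisopropylsilyl)oxy]phenyl}ethan-1-one | [N-]=[N+]=CC(=O)c1c(O[Si](C(C)C)(C(C)C)C(C)C)cc(OC)c(OC)c1OCc1c(OC)cccc1OC
F10 | step 5 | (2S)-2-(2,6-dimethoxyphenyl)-7,8-dimethoxy-5-[(triisopropylsilyl)oxy]chroman-4-one | COc1cc(O[Si](C(C)C)(C(C)C)C(C)C)c2c(c1OC)O[C@H](c1c(OC)cccc1OC)CC2=O
F11 | step 2 | 2-(chloromethyl)-1,3-dimethoxybenzene | COc1cccc(OC)c1CCl
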